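(The data stem from a simulated flask on assumed constants; noise was put on by code.)

What stands in the flask with 20 mM of starting material and 2.00 mM of protic impurity after 4.0 d, and what has brought it there?

| flask | starting material | protic impurity | remark | time |
|---|---|---|---|---|
| midnight | 13 mM | 2 mM | run made earlier |  |
| autumn | 30 mM | 2 mM | run made earlier |  |
| flask | 20 mM | 2.00 mM |  | 4.0 d |

| run | time / d | target / % | isomer of the product / % |
|---|---|---|---|
| midnight | 0.833 | 30.4 | 37.9 |
| midnight | 1.67 | 31.8 | 37.6 |
| midnight | 2.50 | 31.9 | 36.8 |
| midnight | 3.00 | 31.7 | 37.5 |
| autumn | 0.833 | 33.1 | 41.8 |
| autumn | 1.67 | 34.7 | 40.6 |
| autumn | 2.50 | 34.0 | 40.6 |
| autumn | 3.00 | 34.8 | 40.8 |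

(readings scatter by 0.5 percentage points)

1. which holds at 4.0 d: what has brought the reaction to rest, or that it has not come to rest (it is still moving / all of the starting material has reacted / forward and back rates have come level)
2. the target standing at 4.0 d, as a percentage of the starting material charged
3. the isomer of the product standing at 4.0 d, as a percentage of the starting material charged

- the reaction counts as stopped when no species that holds the starting material changes by six tenths of a point or more over the second half of the time

Two chemists read the earlier runs. Both see rest coming early: in the midnight run the target reads 31.8% at 1.67 d and 31.7% at 3.00 d. They part over the percentages.

The first holds that a mixture at rest keeps the same percentages at any charge. The flask should then repeat the run nearer in charge, the midnight run, with 31.7% target and 37.5% isomer of the product.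

The second answers that the autumn run stands 3.1 percentage points higher in target, more than the scatter of 0.5 points. She supposes a fixed loss, with the protic impurity as limiting reagent destroying its own amount of starting material. The active share is then 1 − c(protic impurity)/c(starting material): 84.6% in the midnight run and 93.3% in the autumn run. The midnight total of 69.2% stays below its active share, so she reads the rest as level rates, not as starting material used up.

Dividing each last target reading by the active share gives 37.5% and 37.3%, closer together than the scatter. Their mean, the target share of the active charge 37.4%, gives the flask 33.7% by my reckoning.

The forecast takes her side, though its target figure is not the one I reckoned: forward and back rates have come level, 33.6% target, 39.5% isomer of the product, with the words “These fractions are independent of concentration, as expected for an equilibrium”.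

At 4.0 d the flask holds 33.5% target and 39.5% isomer of the product, and its state is this: forward and back rates have come level.

    starting material ⇌ target (K = 2.80, k = 0.0768 h⁻¹)
    target ⇌ isomer of the product (K = 1.18, k = 0.0880 h⁻¹)
    isomer of the product ⇌ starting material (k = 0.132 h⁻¹)
    starting material ⇌ dormant form (K = 0.421, k = 0.132 h⁻¹)
    starting material + protic impurity → quenched substrate (k = 273 M⁻¹ h⁻¹)

The flask's target stands 1.8 points above the last midnight reading, so the second view holds for this flask. The first view has its region: with the protic impurity held at 2.00 mM, the target stays within 5 points of the flask's value from 8.53 mM of starting material up to at least 160 mM. The neighbouring flask with 8.0 mM of starting material lies below that region. Its active share is 75.0%, and multiplied by the target share 37.4% this gives 28.0%; that neighbouring flask stands at 27.9% target.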